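**Plan**
- Cuts: the interflavan bond C4 (catechin unit)–C8 (epigallocatechin gallate unit); then, in ring C of the lower unit, the C3–C4 and O1–C2 bonds together; last, twelve O-benzyl bonds.
- Enabling feature: in the lower unit O1 and C4H2 sit on the adjacent carbons C8a and C4a of the phloroglucinol ring A. Ring C is therefore the [4+2] adduct of an o-quinone methide (O1=C8a–C4a=C4H2) and a C2=C3 alkene, and that alkene is a Z-enol ester that already is the gallate of the target.
- Forward: aryl aldehyde → aryl alkyne → Z-enol gallate; 3,5-bis(benzyloxy)phenol → salicyl alcohol; a chiral phosphoric acid catalysed oxa-[4+2] cycloaddition of these two achiral pieces builds ring C as fully protected epigallocatechin gallate.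
- (+)-Catechin (chiral pool) is benzylated, oxidised at C4 and joined as its C4 cation to C8 of the lower unit; one hydrogenolysis removes all benzyl groups.
- Stereochemistry: lower C2/C3 cis from the Z alkene (suprafacial addition), their absolute sense from the catalyst; upper C2/C3 bought with catechin; upper C4 by substrate control (attack trans to the C3 oxygen).

Key step: step 5

Remark: the sense of induction of the phosphoric acid in step 5 cannot be taken over from a close precedent; the route is written for the enantiomer of the acid that favours the (2R,3R) adduct.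

**Step 1**
Reactants: 1 3,4,5-tris(benzyloxy)benzaldehyde; 2 dimethyl (1-diazo-2-oxopropyl)phosphonate (Ohira–Bestmann reagent)
Product: 3 5-ethynyl-1,2,3-tris(benzyloxy)benzene
Conditions: 2, K2CO3, MeOH/THF, 0 °C to rt
Reagents that add atoms: dimethyl (1-diazo-2-oxopropyl)phosphonate 2, CC(=O)C(=[N+]=[N-])P(=O)(OC)OC
Why: Seyferth–Gilbert homologation in the Ohira–Bestmann variant: methanolysis of 2 gives the diazomethylphosphonate anion, which olefinates the aldehyde and loses N2 to an alkylidene carbene that rearranges to the terminal alkyne, while benzyl ethers are inert.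

**Step 2**
Reactants: 3 5-ethynyl-1,2,3-tris(benzyloxy)benzene; 4 3,4,5-tris(benzyloxy)benzoic acid
Product: 5 (Z)-2-[3,4,5-tris(benzyloxy)phenyl]ethenyl 3,4,5-tris(benzyloxy)benzoate
Conditions: [RuCl2(p-cymene)]2 (cat.), P(4-ClC6H4)3, DMAP, toluene, 60 °C
Reagents that add atoms: none
Why: Ruthenium-catalysed anti-Markovnikov hydro-acyloxylation of a terminal alkyne through a ruthenium vinylidene, in which the carboxylate adds to the vinylidene α-carbon and protonolysis gives the formal trans-addition product, that is the Z-enol ester.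

**Step 3**
Reactants: 6 3,5-bis(benzyloxy)phenol; 7 paraformaldehyde
Product: 8 2,4-bis(benzyloxy)-6-hydroxybenzaldehyde
Conditions: MgCl2, Et3N, (CH2O)n, MeCN, reflux; then aq. HCl
Reagents that add atoms: formaldehyde (as paraformaldehyde) 7, C=O
Why: Magnesium-mediated ortho-formylation (Casnati–Skattebøl): the magnesium phenoxide delivers formaldehyde only to an ortho carbon (the two are equivalent) and a second equivalent of formaldehyde oxidises the salicyl alkoxide to the aldehyde.

**Step 4**
Reactants: 8 2,4-bis(benzyloxy)-6-hydroxybenzaldehyde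
Product: 9 3,5-bis(benzyloxy)-2-(hydroxymethyl)phenol
Conditions: NaBH4, THF/MeOH, 0 °C; pH 7 buffer work-up, no silica, used at once
Reagents that add atoms: none
Why: Hydride reduction of the aldehyde; the acid-labile 2,4,6-trioxygenated benzyl alcohol is kept away from acid and carried on crude.

**Step 5**
Reactants: 9 3,5-bis(benzyloxy)-2-(hydroxymethyl)phenol; 5 (Z)-2-[3,4,5-tris(benzyloxy)phenyl]ethenyl 3,4,5-tris(benzyloxy)benzoate
Product: 11 (2R,3R)-5,7-bis(benzyloxy)-2-[3,4,5-tris(benzyloxy)phenyl]chroman-3-yl 3,4,5-tris(benzyloxy)benzoate (octa-O-benzyl EGCG), via o-quinone methide 10 (not isolated)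
Conditions: 3,3'-bis(2,4,6-triisopropylphenyl)-1,1'-binaphthyl-2,2'-diyl hydrogen phosphate (10 mol %, the enantiomer that delivers (2R,3R)-11), 5 Å MS, toluene, −20 °C to 0 °C, 9 added slowly to 5 (2 equiv)
Reagents that add atoms: none
Why: Proposed new method: the phosphoric acid dehydrates 9 to the o-quinone methide 10 and stays hydrogen-bonded to its carbonyl oxygen, which lowers the LUMO of the 1-oxadiene O1=C8a–C4a=C4H2 so that it adds to the Z-alkene 5 in an inverse-electron-demand oxa-[4+2] cycloaddition that is concerted but asynchronous, the C4–C3 bond running ahead of the O1–C2 bond; the closest known reaction types are the thermal o-quinone methide/styrene cycloaddition that gives flavans and the chiral phosphoric acid catalysed [4+2] cycloadditions of o-quinone methides made in the flask from o-hydroxybenzyl alcohols with vinylarenes, and the new elements are the β-acyloxystyrene dienophile and enantiocontrol with an unsubstituted methide carbon. Ring C closes as the six-membered ring of a suprafacial [4π+2π] cycloaddition (in the stepwise limit, a six-membered closure of the phenolic oxygen onto the C2 benzylic cation). The cis relation of C2 and C3 is a copy of the Z geometry of 5, because both new bonds form on the same face of the alkene. The absolute configuration (2R,3R) should come from the chiral phosphate bound at O1, whose 2,4,6-triisopropylphenyl groups flank the place where the C2 aryl group must dock, so that one enantiotopic face of 5 is preferred. The regiochemistry needed (CH2 to the acyloxy carbon, O to the aryl carbon) is secured by the 4-alkoxyaryl ring B, which stabilises positive charge at C2 far better than the ester oxygen, whose lone pair is engaged by the galloyl carbonyl, can at C3. Self-condensation of 10 with the electron-rich rings of 9 or 11 is held back by slow addition of 9 to an excess of 5 at low temperature, and the weak acid should keep the pathway concerted so that the cis geometry is not lost through a free cation.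

**Step 6**
Reactants: 12 (+)-catechin; 13 benzyl bromide
Product: 14 (2R,3S)-5,7-bis(benzyloxy)-2-[3,4-bis(benzyloxy)phenyl]chroman-3-ol
Conditions: BnBr, K2CO3, DMF, 0 °C to rt, argon
Reagents that add atoms: benzyl bromide 13, BrCc1ccccc1
Why: Williamson etherification of the four phenols; carbonate does not deprotonate the aliphatic 3-OH, and low temperature under inert gas guards against base-induced epimerisation at C2.

**Step 7**
Reactants: 14 (2R,3S)-5,7-bis(benzyloxy)-2-[3,4-bis(benzyloxy)phenyl]chroman-3-ol; 15 2-ethoxyethanol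
Product: 16 (2R,3S,4S)-5,7-bis(benzyloxy)-2-[3,4-bis(benzyloxy)phenyl]-4-(2-ethoxyethoxy)chroman-3-ol
Conditions: DDQ, EtOCH2CH2OH, CH2Cl2, rt
Reagents that add atoms: 2-ethoxyethanol 15, CCOCCO
Why: DDQ benzylic oxidation: hydride abstraction from C4 gives the cation stabilised by ring A, which the alcohol should trap cis to the 3-OH; the configuration of this centre is of no consequence because step 8 ionises it again.

**Step 8**
Reactants: 16 (2R,3S,4S)-5,7-bis(benzyloxy)-2-[3,4-bis(benzyloxy)phenyl]-4-(2-ethoxyethoxy)chroman-3-ol; 11 octa-O-benzyl EGCG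
Product: 17 (2R,3R)-5,7-bis(benzyloxy)-8-{(2R,3S,4S)-5,7-bis(benzyloxy)-2-[3,4-bis(benzyloxy)phenyl]-3-hydroxychroman-4-yl}-2-[3,4,5-tris(benzyloxy)phenyl]chroman-3-yl 3,4,5-tris(benzyloxy)benzoate
Conditions: TMSOTf (cat.), CH2Cl2, −78 °C, 11 in excess (recovered); aq. NaHCO3
Reagents that add atoms: none
Why: Friedel–Crafts-type arylation of a flavan-4-yl cation: TMSOTf ionises the 4-alkoxy group and C8 of the 5,7-dibenzyloxy ring A of 11, its most nucleophilic position, attacks the planar C4 cation on the face opposite to the C3 oxygen, which sets the 3,4-trans (4S, 4α) configuration.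

**Step 9**
Reactants: 17 dodeca-O-benzyl dimer
Product: 18 catechin-(4α→8)-epigallocatechin 3-O-gallate (CNP0246304.1)
Conditions: H2 (1 atm), Pd(OH)2/C, THF/MeOH/H2O, rt
Reagents that add atoms: none
Why: Hydrogenolysis of the twelve benzyl ethers; under these mild conditions the gallate ester, the pyran C2–O bonds and the C4–C8 bond should be retained, and no stereocentre is touched.

**Compound list**
1 | 3,4,5-tris(benzyloxy)benzaldehyde | O=Cc1cc(OCc2ccccc2)c(OCc2ccccc2)c(OCc2ccccc2)c1 | starting material
2 | dimethyl (1-diazo-2-oxopropyl)phosphonate | CC(=O)C(=[N+]=[N-])P(=O)(OC)OC | starting material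
3 | 5-ethynyl-1,2,3-tris(benzyloxy)benzene | C#Cc1cc(OCc2ccccc2)c(OCc2ccccc2)c(OCc2ccccc2)c1 | intermediate
4 | 3,4,5-tris(benzyloxy)benzoic acid | OC(=O)c1cc(OCc2ccccc2)c(OCc2ccccc2)c(OCc2ccccc2)c1 | starting material
5 | (Z)-2-[3,4,5-tris(benzyloxy)phenyl]ethenyl 3,4,5-tris(benzyloxy)benzoate | O=C(O/C=C\c1cc(OCc2ccccc2)c(OCc2ccccc2)c(OCc2ccccc2)c1)c1cc(OCc2ccccc2)c(OCc2ccccc2)c(OCc2ccccc2)c1 | intermediate
6 | 3,5-bis(benzyloxy)phenol | Oc1cc(OCc2ccccc2)cc(OCc2ccccc2)c1 | starting material
7 | paraformaldehyde (formaldehyde unit) | C=O | starting material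
8 | 2,4-bis(benzyloxy)-6-hydroxybenzaldehyde | O=Cc1c(O)cc(OCc2ccccc2)cc1OCc1ccccc1 | intermediate
9 | 3,5-bis(benzyloxy)-2-(hydroxymethyl)phenol | OCc1c(O)cc(OCc2ccccc2)cc1OCc1ccccc1 | intermediate
10 | 3,5-bis(benzyloxy)-6-methylidenecyclohexa-2,4-dien-1-one (o-quinone methide) | C=C1C(=O)C=C(OCc2ccccc2)C=C1OCc1ccccc1 | intermediate (not isolated)
11 | (2R,3R)-5,7-bis(benzyloxy)-2-[3,4,5-tris(benzyloxy)phenyl]chroman-3-yl 3,4,5-tris(benzyloxy)benzoate | O=C(O[C@@H]1Cc2c(OCc3ccccc3)cc(OCc3ccccc3)cc2O[C@@H]1c1cc(OCc2ccccc2)c(OCc2ccccc2)c(OCc2ccccc2)c1)c1cc(OCc2ccccc2)c(OCc2ccccc2)c(OCc2ccccc2)c1 | intermediate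
12 | (+)-catechin, (2R,3S) | C1c2c(O)cc(O)cc2O[C@H](c2ccc(O)c(O)c2)[C@H]1O | starting material
13 | benzyl bromide | BrCc1ccccc1 | starting material
14 | (2R,3S)-5,7-bis(benzyloxy)-2-[3,4-bis(benzyloxy)phenyl]chroman-3-ol | C1c2c(OCc3ccccc3)cc(OCc3ccccc3)cc2O[C@H](c2ccc(OCc3ccccc3)c(OCc3ccccc3)c2)[C@H]1O | intermediate
15 | 2-ethoxyethanol | CCOCCO | starting material
16 | (2R,3S,4S)-5,7-bis(benzyloxy)-2-[3,4-bis(benzyloxy)phenyl]-4-(2-ethoxyethoxy)chroman-3-ol | CCOCCO[C@H]1c2c(OCc3ccccc3)cc(OCc3ccccc3)cc2O[C@H](c2ccc(OCc3ccccc3)c(OCc3ccccc3)c2)[C@H]1O | intermediate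
17 | dodeca-O-benzyl catechin-(4α→8)-epigallocatechin 3-O-gallate (upper 3-OH free) | O=C(O[C@@H]1Cc2c(OCc5ccccc5)cc(OCc5ccccc5)c([C@@H]3c4c(OCc5ccccc5)cc(OCc5ccccc5)cc4O[C@H](c4ccc(OCc5ccccc5)c(OCc5ccccc5)c4)[C@H]3O)c2O[C@@H]1c1cc(OCc5ccccc5)c(OCc5ccccc5)c(OCc5ccccc5)c1)c1cc(OCc5ccccc5)c(OCc5ccccc5)c(OCc5ccccc5)c1 | intermediate
18 | catechin-(4α→8)-epigallocatechin 3-O-gallate, (2R,3R) lower unit, (2R,3S,4S) upper unit | O=C(O[C@@H]1Cc2c(O)cc(O)c([C@@H]3c4c(O)cc(O)cc4O[C@H](c4ccc(O)c(O)c4)[C@H]3O)c2O[C@@H]1c1cc(O)c(O)c(O)c1)c1cc(O)c(O)c(O)c1 | target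

**Totals**
Total step count: 9. Longest linear sequence: 5 steps (1 → 2 → 5 → 8 → 9, or equally 3 → 4 → 5 → 8 → 9).

**Steps most likely to fail**

Step 5 (proposed new method). The acid binds the o-quinone methide at one point only, so enantiofacial discrimination may be poor. A stepwise cationic pathway with bond rotation or participation of the neighbouring ester could erode the cis relation. The ester oxygen could reverse the regiochemistry. The electron-rich methide could self-condense before it meets the alkene. A mere shortfall in enantiomeric purity is purged at step 8 by chromatographic separation of diastereomers. Fallback with known chemistry: the de novo ring construction is given up, and commercially available (−)-epigallocatechin 3-O-gallate F1 is per-O-benzylated with benzyl bromide 13 (K2CO3, DMF, 0 °C to rt, argon), a plain phenol alkylation. The fallback sets out from 13 and returns to the route at 11.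

Step 8. The electrophile can self-condense through its own ring A when the valuable nucleophile cannot be used in large excess, and some loss of 3,4-trans selectivity or attack at C6 is possible. Fallback by bromine capping: compound 14 is brominated at C8 (NBS, CH2Cl2, −20 °C) to (2R,3S)-8-bromo-5,7-bis(benzyloxy)-2-[3,4-bis(benzyloxy)phenyl]chroman-3-ol F2. This is oxidised with DDQ and 2-ethoxyethanol to the capped 4-(2-ethoxyethoxy) electrophile F3, which cannot attack itself. F3 is coupled with an equimolar amount of 11 (BF3·OEt2, CH2Cl2, −78 to −30 °C) to give the 8-bromo dodeca-O-benzyl dimer F4. Hydrogenolysis (H2, Pd(OH)2/C, Et3N, THF/MeOH/H2O) removes the bromine together with the benzyl groups. The fallback sets out from 14 and returns at 18.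

Step 2. Z selectivity may erode, or Markovnikov addition may compete, with these bulky electron-rich partners, and the alkene isomers would be hard to separate. Fallback by stereoretentive C–O coupling: alkyne 3 undergoes rhodium-catalysed trans-hydroboration (pinacolborane, [RhCl(cod)]2, P(i-Pr)3, Et3N, cyclohexane, rt) to the (Z)-alkenyl pinacol boronate F5. KHF2 in MeOH/H2O converts it to potassium (Z)-trifluoro{2-[3,4,5-tris(benzyloxy)phenyl]ethenyl}borate F6. Copper-catalysed oxidative coupling of F6 with acid 4 (CuBr, DMAP, 4 Å MS, O2, MeCN) should give the enol ester with retention of the Z geometry. The fallback sets out from 3 and returns at 5.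

**Further compounds**
F1 | step 5 | (−)-epigallocatechin 3-O-gallate | O=C(O[C@@H]1Cc2c(O)cc(O)cc2O[C@@H]1c1cc(O)c(O)c(O)c1)c1cc(O)c(O)c(O)c1
F2 | step 8 | (2R,3S)-8-bromo-5,7-bis(benzyloxy)-2-[3,4-bis(benzyloxy)phenyl]chroman-3-ol | C1c2c(OCc3ccccc3)cc(OCc3ccccc3)c(Br)c2O[C@H](c2ccc(OCc3ccccc3)c(OCc3ccccc3)c2)[C@H]1O
F3 | step 8 | (2R,3S,4S)-8-bromo-5,7-bis(benzyloxy)-2-[3,4-bis(benzyloxy)phenyl]-4-(2-ethoxyethoxy)chroman-3-ol | CCOCCO[C@H]1c2c(OCc3ccccc3)cc(OCc3ccccc3)c(Br)c2O[C@H](c2ccc(OCc3ccccc3)c(OCc3ccccc3)c2)[C@H]1O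
F4 | step 8 | 8-bromo (upper unit) dodeca-O-benzyl catechin-(4α→8)-epigallocatechin 3-O-gallate | O=C(O[C@@H]1Cc2c(OCc5ccccc5)cc(OCc5ccccc5)c([C@@H]3c4c(OCc5ccccc5)cc(OCc5ccccc5)c(Br)c4O[C@H](c4ccc(OCc5ccccc5)c(OCc5ccccc5)c4)[C@H]3O)c2O[C@@H]1c1cc(OCc5ccccc5)c(OCc5ccccc5)c(OCc5ccccc5)c1)c1cc(OCc5ccccc5)c(OCc5ccccc5)c(OCc5ccccc5)c1
F5 | step 2 | (Z)-4,4,5,5-tetramethyl-2-{2-[3,4,5-tris(benzyloxy)phenyl]ethenyl}-1,3,2-dioxaborolane | CC1(C)OB(/C=C\c2cc(OCc3ccccc3)c(OCc3ccccc3)c(OCc3ccccc3)c2)OC1(C)C
F6 | step 2 | potassium (Z)-trifluoro{2-[3,4,5-tris(benzyloxy)phenyl]ethenyl}borate | [K+].F[B-](F)(F)/C=C\c1cc(OCc2ccccc2)c(OCc2ccccc2)c(OCc2ccccc2)c1
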